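**Assumptions.** The target is prepared as the free base. In step 4 the (R)-antipode of the pyridine–oxazoline ligand is assumed to be the one that gives (2S), by transposing the accepted facial model of the (S)-ligand with cyclic enones to the chromone; both antipodes are available, so the sense would be checked on a model chromone first. Compounds 1, 5 and 12 are taken as commercial.

## Structural features

The target is a flavanone alkaloid: ring A (benzene, C4a–C5–C6–C7–C8–C8a) is fused to ring C (dihydropyranone, O1–C2–C3–C4), ring B (4-hydroxyphenyl) sits on C2, and ring D (N-methylpiperidine) is joined through its C2' to C6. Ring A carries five substituents; C6 is its only carbon-substituted position lying between two oxygen-bearing carbons (C5–OH, hydrogen-bonded to the C4 carbonyl, and C7–OH), while C8 is unsubstituted. The two stereocenters, C2 (S) and C2' (S), are seven bonds apart across ring A, so neither can control the other and each must be set on its own. C2 is fragile: base opens ring C by retro-oxa-Michael reaction to a 2'-hydroxychalcone, which racemizes C2 and, because O5 is also free, can close again through O5 and so move ring D from C6 to C8 (Wessely–Moser-type isomerization). C2' is a benzylic amine flanked by two phenols and can ionize in a retro-Mannich sense under hot acid. The real difficulty is therefore to attach ring D at C6 and not at C8, with defined configuration at C2', on a ring whose two open positions are nearly equivalent toward electrophiles. The key step exploits exactly this: a carbon substituent flanked by two oxygenated carbons is the pattern produced when a ketene and an ynol ether are merged into a benzene ring, and the C6–C2' bond then arrives as the alkyne–carbon bond of a fragment taken from (S)-pipecolic acid, so that ring A is built last onto a preformed pyranone whose ring oxygen already defines O1.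

## Logic of the disconnections

**16 from 15.** The O7–Si and O4'–Si bonds are cut. The phenols stay masked until the end so that ring A is less nucleophilic during N-methylation and no phenoxide is ever present beside the C2 center. The gain is small; the demand is a desilylation that is not basic.

**15 from 14.** The N–CH3 bond is cut. The methyl group is added late because a basic tertiary amine would interfere with ketene chemistry and with the palladium step. The forward step must methylate nitrogen without touching the C4 ketone or C8.

**14 from 13.** The N–CO2t-Bu bond is restored. The carbamate keeps nitrogen non-basic and non-nucleophilic through steps 1, 3 and 4. The forward step must remove it without ionizing the C6–C2' benzylic position.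

**13 from 11 and 12.** The C2–C1(ring B) bond is cut. This removes ring B and the C2 stereocenter in one operation and leaves a flat chromone that has no base-labile center. The forward step must deliver the aryl group to one face of C2 under catalyst control, with the free 5-OH and the remote C2' center as spectators.

**11 from 7 and 4 (key).** Four bonds of ring A are cut: C5–C6 and C7–C8 (formed by cycloaddition), C4a–C5 (formed by electrocyclization) and C8–C8a (formed by a 1,2-shift). Cutting here turns the regiochemical problem into a matter of connectivity: C4a and C8a come from C3 and C2 of the pyranone in 7, C5 and C8 from its diazoacetyl carbons, and C6 and C7 from the alkyne carbons of 4. The gain is all of ring A with its five substituents, O5 and O7 already differentiated (free OH and silyl ether), and C2' carried in intact. The forward step demands a regiospecific ketene–alkyne union and selective generation of the ketene beside a pyranone chromophore.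

**7 from 5.** The bond between the acyl carbon (future C5) and the diazo carbon (future C8) is cut. This leads back to a commercial pyranone acid. The forward step is an acylation of diazomethane.

**4 from 1.** One carbon is inserted between C2' and the ester carbonyl of 1: the C2'–C(alkyne) bond and the alkyne itself are formed, the inserted carbon becomes C6, and the ester carbonyl carbon with its oxygen becomes C7 and O7. This takes C2' from the chiral pool. The forward step must not enolize the α-amino ester and must move C2' with retention.

## Other disconnections considered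

**Alternative 1:** (the first that comes to mind) Cut C6–C2' in the Mannich sense. The forward key step is an aza-Friedel–Crafts reaction of (2S)-naringenin A1 with the cyclic iminium ion 1-methyl-2,3,4,5-tetrahydropyridinium A2. C6 and C8 of A1 are both activated by two flanking oxygens, so the 8-substituted regioisomer A3 and bis-adducts are expected beside the target. A2 is planar and achiral, so C2' would form without control. The amine and heat needed for the reaction are also the conditions that open ring C. The chosen plan fixes C6 by construction and buys C2' from the chiral pool.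

**Alternative 2:** Cut C4a–C5 and fold a β-carbonyl chain: Dieckmann cyclization and aromatization of the pyranone keto ester A4 to the dihydroxychromone A5, as in the biosynthesis of ring A. The regiochemistry would also be fixed by the preformed pyranone. However, the enolate that must form next to C2' is β to the carbamate nitrogen and can expel it (retro-aza-Michael reaction), which endangers the only chiral-pool center. A4 also needs its own multi-step assembly by lateral acylation of a 2-methylpyranone ester. The chosen benzannulation has no anionic intermediate beside C2' and reaches the same ring in one operation from two short fragments.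

**Alternative 3:** Cut C6–C2' with reversed polarity: Negishi coupling of the aryl bromide A6 with the configurationally defined α-amino organozinc A7. A6 requires bromination at C6 and not C8, which is the original regiochemical problem in another form. A7 depends on asymmetric deprotonation of N-Boc-piperidine, which is slow and weakly selective. A secondary alkylzinc must then couple at a carbon flanked by two ortho alkoxy groups, where β-hydride elimination competes. Both the regiochemistry and the C2' configuration would rest on the weakest links.

Key step: step 3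

## Route

Step 1
Reactants: 1 1-tert-butyl 2-methyl (2S)-piperidine-1,2-dicarboxylate
Product: 4 tert-butyl (2S)-2-({[tri(propan-2-yl)silyl]oxy}ethynyl)piperidine-1-carboxylate, via lithium dibromoenolate 2 (not isolated), via lithium ynolate 3 (not isolated)
Conditions: CH2Br2, lithium 2,2,6,6-tetramethylpiperidide, THF, −78 °C; add 1; LiN(SiMe3)2, −78 °C; n-BuLi, −78 → 0 °C; then i-Pr3SiCl, −78 → 0 °C
Reagents that add atoms: dibromomethane BrCBr; chlorotri(propan-2-yl)silane CC(C)[Si](Cl)(C(C)C)C(C)C
Why: Kowalski ester homologation stopped at the ynolate: (dibromomethyl)lithium adds to the ester, the dibromomethyl ketone is enolized at once on the dibromo side to 2, and bromine–lithium exchange triggers a 1,2-shift of the C2' carbon with retention to give 3, which the bulky silyl chloride traps on oxygen. C2' is never α to a free carbonyl in the presence of base, so the (S) configuration of 1 should be carried into 4.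

Step 2
Reactants: 5 4-oxo-4H-pyran-2-carboxylic acid (comanic acid)
Product: 7 2-(2-diazoacetyl)-4H-pyran-4-one, via acid chloride 6 (not isolated)
Conditions: (COCl)2, cat. DMF, CH2Cl2, 0 → 20 °C; evaporate; CH2N2 (excess), Et2O/THF, 0 °C
Reagents that add atoms: diazomethane C=[N+]=[N-]
Why: First stage of the Arndt–Eistert sequence: acylation of diazomethane by 6, with the second equivalent of diazomethane taking up HCl. The acid chloride is far more electrophilic than the vinylogous ester carbonyl or the ring double bonds, so acylation should be complete at 0 °C before any cycloaddition to the pyranone.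

Step 3
Reactants: 7 2-(2-diazoacetyl)-4H-pyran-4-one; 4 tert-butyl (2S)-2-({[tri(propan-2-yl)silyl]oxy}ethynyl)piperidine-1-carboxylate
Product: 11 tert-butyl (2S)-2-(5-hydroxy-4-oxo-7-{[tri(propan-2-yl)silyl]oxy}-4H-chromen-6-yl)piperidine-1-carboxylate, via pyranonylketene 8 (not isolated), via vinylcyclobutenone 9 (not isolated), via dienylketene 10 (not isolated)
Conditions: 4 (1.3 equiv), hν (365 nm), degassed ClCH2CH2Cl, 20 °C; then 80 °C
Reagents that add atoms: none
Why: Irradiation at 365 nm excites the diazoketone, which loses N2 with 1,2-shift of the pyranonyl carbon (Wolff rearrangement) to give ketene 8, forming the future C8–C8a bond. The electron-rich alkyne 4 then adds across the ketene C=C bond in a [2+2] cycloaddition in which its nucleophilic carbon, the one bearing C2', bonds to the ketene carbonyl carbon, giving cyclobutenone 9 (future C5–C6 and C7–C8 bonds). Four-electron electrocyclic opening of 9 gives dienylketene 10, and thermal six-electron disrotatory electrocyclization onto C3 of the pyranone followed by enolization closes ring A (C4a–C5 bond) and liberates the 5-OH. The closest known reaction type is the Danheiser benzannulation in its photochemical Wolff form with siloxyalkynes, which is established for aryl, heteroaryl and alkenyl diazomethyl ketones. The four-membered ring closes by [2+2] cycloaddition and is transient; ring A closes by 6π electrocyclization. No new stereocenter survives, since the sp3 carbon of 9 becomes planar on ring opening, and C2' is a spectator under neutral, non-ionic conditions and should keep its (S) configuration. The regiochemistry needed is that the C2'-bearing carbon ends between the two oxygenated carbons and that the ring oxygen ends para to it: the first is secured by the polarization of the siloxyalkyne, the second because O1 is already part of the pyranone and only its C3 can take part in the electrocyclization. Capture of the ketene by the product phenol is disfavoured because the 5-OH is hydrogen-bonded to the C4 carbonyl and shielded by ring D.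

Step 4
Reactants: 11 tert-butyl (2S)-2-(5-hydroxy-4-oxo-7-{[tri(propan-2-yl)silyl]oxy}-4H-chromen-6-yl)piperidine-1-carboxylate; 12 {4-[(tert-butyldimethylsilyl)oxy]phenyl}boronic acid
Product: 13 tert-butyl (2S)-2-[(2S)-2-{4-[(tert-butyldimethylsilyl)oxy]phenyl}-5-hydroxy-4-oxo-7-{[tri(propan-2-yl)silyl]oxy}-3,4-dihydro-2H-chromen-6-yl]piperidine-1-carboxylate
Conditions: 12 (2.5 equiv), Pd(OCOCF3)2 (10 mol %), (R)-4-tert-butyl-2-(pyridin-2-yl)-4,5-dihydro-1,3-oxazole (12 mol %), NH4PF6 (30 mol %), H2O (5 equiv), ClCH2CH2Cl, 60 °C
Reagents that add atoms: none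
Why: Asymmetric conjugate addition of an arylboronic acid to a chromone catalysed by divalent palladium with a pyridine–oxazoline ligand: transmetalation, enantio-determining insertion of C2=C3 into the aryl–palladium bond and protonolysis of the enolate by water. The new C2 center is set by the ligand, whose tert-butyl group blocks one face of the bound chromone; C2' is too remote to compete. The weakly acidic aqueous medium should leave carbamate, silyl ethers and the new β-aryloxy ketone untouched.

Step 5
Reactants: 13 tert-butyl (2S)-2-[(2S)-2-{4-[(tert-butyldimethylsilyl)oxy]phenyl}-5-hydroxy-4-oxo-7-{[tri(propan-2-yl)silyl]oxy}-3,4-dihydro-2H-chromen-6-yl]piperidine-1-carboxylate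
Product: 14 (2S)-2-{4-[(tert-butyldimethylsilyl)oxy]phenyl}-5-hydroxy-6-[(2S)-piperidin-2-yl]-7-{[tri(propan-2-yl)silyl]oxy}-2,3-dihydro-4H-chromen-4-one
Conditions: CF3CO2H/CH2Cl2 (1:4), 0 °C; cold aq. NaHCO3 (pH ≤ 8)
Reagents that add atoms: none
Why: Acidolysis of the tert-butyl carbamate; aryl silyl ethers and the flavanone should survive cold, brief acid. The ammonium ion formed is a poor leaving group at 0 °C, so C2' should not ionize, and the mildly basic work-up stays below the pH at which ring C opens.

Step 6
Reactants: 14 (2S)-2-{4-[(tert-butyldimethylsilyl)oxy]phenyl}-5-hydroxy-6-[(2S)-piperidin-2-yl]-7-{[tri(propan-2-yl)silyl]oxy}-2,3-dihydro-4H-chromen-4-one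
Product: 15 (2S)-2-{4-[(tert-butyldimethylsilyl)oxy]phenyl}-5-hydroxy-6-[(2S)-1-methylpiperidin-2-yl]-7-{[tri(propan-2-yl)silyl]oxy}-2,3-dihydro-4H-chromen-4-one
Conditions: aq. HCHO (37 %, 1.5 equiv), NaBH(OAc)3, AcOH, ClCH2CH2Cl, 0 → 20 °C
Reagents that add atoms: formaldehyde C=O
Why: Reductive amination: condensation of the secondary amine with formaldehyde and hydride reduction in situ by a reagent that does not reduce the hydrogen-bonded aryl ketone. Ring A is still silylated at O7, which lowers its reactivity toward formaldehyde at C8; no stereocenter is involved.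

Step 7
Reactants: 15 (2S)-2-{4-[(tert-butyldimethylsilyl)oxy]phenyl}-5-hydroxy-6-[(2S)-1-methylpiperidin-2-yl]-7-{[tri(propan-2-yl)silyl]oxy}-2,3-dihydro-4H-chromen-4-one
Product: 16 (2S)-5,7-dihydroxy-2-(4-hydroxyphenyl)-6-[(2S)-1-methylpiperidin-2-yl]-2,3-dihydro-4H-chromen-4-one
Conditions: HF·pyridine, THF/pyridine, 0 → 20 °C; pH 7 phosphate buffer
Reagents that add atoms: none
Why: Fluoride cleavage of both aryl silyl ethers under acidic, buffered conditions. No free phenoxide is generated, so retro-oxa-Michael opening of ring C (loss of C2 configuration and migration of ring D to C8) should be avoided.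

## Compound list

1 | 1-tert-butyl 2-methyl (2S)-piperidine-1,2-dicarboxylate | CC(C)(C)OC(=O)N1CCCC[C@H]1C(=O)OC | starting material
2 | lithium 2,2-dibromo-1-[(2S)-1-(tert-butoxycarbonyl)piperidin-2-yl]ethen-1-olate | CC(C)(C)OC(=O)N1CCCC[C@H]1C([O-])=C(Br)Br.[Li+] | intermediate
3 | lithium 2-[(2S)-1-(tert-butoxycarbonyl)piperidin-2-yl]ethyn-1-olate | CC(C)(C)OC(=O)N1CCCC[C@H]1C#C[O-].[Li+] | intermediate
4 | tert-butyl (2S)-2-({[tri(propan-2-yl)silyl]oxy}ethynyl)piperidine-1-carboxylate | CC(C)(C)OC(=O)N1CCCC[C@H]1C#CO[Si](C(C)C)(C(C)C)C(C)C | intermediate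
5 | 4-oxo-4H-pyran-2-carboxylic acid (comanic acid) | OC(=O)C1=CC(=O)C=CO1 | starting material
6 | 4-oxo-4H-pyran-2-carbonyl chloride | ClC(=O)C1=CC(=O)C=CO1 | intermediate
7 | 2-(2-diazoacetyl)-4H-pyran-4-one | [N-]=[N+]=CC(=O)C1=CC(=O)C=CO1 | intermediate
8 | 2-(4-oxo-4H-pyran-2-yl)ethen-1-one | O=C=CC1=CC(=O)C=CO1 | intermediate
9 | tert-butyl (2S)-2-[4-oxo-3-(4-oxo-4H-pyran-2-yl)-2-{[tri(propan-2-yl)silyl]oxy}cyclobut-1-en-1-yl]piperidine-1-carboxylate (both epimers at the cyclobutene sp3 carbon) | CC(C)(C)OC(=O)N1CCCC[C@H]1C1=C(O[Si](C(C)C)(C(C)C)C(C)C)C(C1=O)C1=CC(=O)C=CO1 | intermediate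
10 | tert-butyl (2S)-2-[(3E)-1-oxo-4-(4-oxo-4H-pyran-2-yl)-3-{[tri(propan-2-yl)silyl]oxy}buta-1,3-dien-2-yl]piperidine-1-carboxylate | CC(C)(C)OC(=O)N1CCCC[C@H]1C(=C=O)/C(O[Si](C(C)C)(C(C)C)C(C)C)=C\C1=CC(=O)C=CO1 | intermediate
11 | tert-butyl (2S)-2-(5-hydroxy-4-oxo-7-{[tri(propan-2-yl)silyl]oxy}-4H-chromen-6-yl)piperidine-1-carboxylate | CC(C)(C)OC(=O)N1CCCC[C@H]1c1c(O[Si](C(C)C)(C(C)C)C(C)C)cc2OC=CC(=O)c2c1O | intermediate
12 | {4-[(tert-butyldimethylsilyl)oxy]phenyl}boronic acid | CC(C)(C)[Si](C)(C)Oc1ccc(cc1)B(O)O | starting material
13 | tert-butyl (2S)-2-[(2S)-2-{4-[(tert-butyldimethylsilyl)oxy]phenyl}-5-hydroxy-4-oxo-7-{[tri(propan-2-yl)silyl]oxy}-3,4-dihydro-2H-chromen-6-yl]piperidine-1-carboxylate | CC(C)(C)OC(=O)N1CCCC[C@H]1c1c(O[Si](C(C)C)(C(C)C)C(C)C)cc2c(c1O)C(=O)C[C@@H](c1ccc(O[Si](C)(C)C(C)(C)C)cc1)O2 | intermediate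
14 | (2S)-2-{4-[(tert-butyldimethylsilyl)oxy]phenyl}-5-hydroxy-6-[(2S)-piperidin-2-yl]-7-{[tri(propan-2-yl)silyl]oxy}-2,3-dihydro-4H-chromen-4-one | N1CCCC[C@H]1c1c(O[Si](C(C)C)(C(C)C)C(C)C)cc2c(c1O)C(=O)C[C@@H](c1ccc(O[Si](C)(C)C(C)(C)C)cc1)O2 | intermediate
15 | (2S)-2-{4-[(tert-butyldimethylsilyl)oxy]phenyl}-5-hydroxy-6-[(2S)-1-methylpiperidin-2-yl]-7-{[tri(propan-2-yl)silyl]oxy}-2,3-dihydro-4H-chromen-4-one | CN1CCCC[C@H]1c1c(O[Si](C(C)C)(C(C)C)C(C)C)cc2c(c1O)C(=O)C[C@@H](c1ccc(O[Si](C)(C)C(C)(C)C)cc1)O2 | intermediate
16 | (2S)-5,7-dihydroxy-2-(4-hydroxyphenyl)-6-[(2S)-1-methylpiperidin-2-yl]-2,3-dihydro-4H-chromen-4-one | CN1CCCC[C@H]1c1c(O)cc2c(c1O)C(=O)C[C@@H](c1ccc(O)cc1)O2 | target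

## Step count and least certain steps

Total: 7 steps. Longest linear sequence: 6 steps (1, 3, 4, 5, 6, 7); step 2 is a one-step branch.

**Step 3 (key).** The ketene may be lost before the hindered alkyne captures it, through competing photoreactions (dimerization or ring contraction of the pyranone chromophore, cycloaddition of the diazo dipole to the electron-rich alkyne) or through ketene dimerization. The fallback sets out from 7 and comes back at 11, and makes the ketene in the dark. Wolff rearrangement of 7 in aqueous THF with PhCO2Ag and Et3N would give (4-oxo-4H-pyran-2-yl)acetic acid F1. Treatment with (COCl)2 and cat. DMF at 0 °C would give (4-oxo-4H-pyran-2-yl)acetyl chloride F2. Slow addition of F2 to 4 and i-Pr2NEt in toluene at 80 °C would generate 8 by dehydrochlorination at low stationary concentration, and the thermal sequence through 9 and 10 would then give 11.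

**Step 4.** Facial selectivity may be poor or turnover may stall, because the 5-hydroxy-4-keto unit can chelate divalent palladium and the ligand model is untested beside a bulky 6-substituent; protodeboronation of the electron-rich boronic acid also competes. The fallback sets out from 11 and comes back at 13; it introduces the aryl group without stereocontrol and sets C2 by hydrogenation. Oxidative boron–Heck arylation of 11 with 12 (Pd(OCOCF3)2, 2,3-dichloro-5,6-dicyano-1,4-benzoquinone as oxidant) would give the flavone tert-butyl (2S)-2-(2-{4-[(tert-butyldimethylsilyl)oxy]phenyl}-5-hydroxy-4-oxo-7-{[tri(propan-2-yl)silyl]oxy}-4H-chromen-6-yl)piperidine-1-carboxylate F3. Asymmetric hydrogenation of its C2=C3 bond with a chiral ruthenium N-heterocyclic carbene catalyst generated from [Ru(cod)(2-methylallyl)2] should give 13 together with the over-reduced tert-butyl (2S)-2-[(2S,4S)-2-{4-[(tert-butyldimethylsilyl)oxy]phenyl}-4,5-dihydroxy-7-{[tri(propan-2-yl)silyl]oxy}-3,4-dihydro-2H-chromen-6-yl]piperidine-1-carboxylate F4. MnO2 would return F4 to 13.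

**Step 1.** Configuration at C2' may be lost by enolization of the α-amino ester before the carbenoid has added, or n-BuLi may attack the carbamate during the warm exchange and rearrangement stage. The fallback sets out from 1 and comes back at 3 (and so at 4); it replaces the carbenoid rearrangement by oxidation of an acetylide. Reduction of 1 with i-Bu2AlH in toluene at −78 °C would give tert-butyl (2S)-2-formylpiperidine-1-carboxylate F5. Dimethyl (1-diazo-2-oxopropyl)phosphonate with K2CO3 in MeOH at 0 °C would give tert-butyl (2S)-2-ethynylpiperidine-1-carboxylate F6. Deprotonation of F6 with n-BuLi (1 equiv) and oxidation with LiOOt-Bu (from t-BuOOH and LiN(SiMe3)2) in THF at −78 → 0 °C would give the same ynolate 3, which is silylated as in step 1.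

**Step 6.** Formaldehyde may attack C8 of ring A (para to the free 5-hydroxyl) in competition with N-methylation. The fallback sets out from 14 and comes back at 15, and avoids formaldehyde. N-Formylation of 14 with 2,2,2-trifluoroethyl formate would give (2S)-2-[(2S)-2-{4-[(tert-butyldimethylsilyl)oxy]phenyl}-5-hydroxy-4-oxo-7-{[tri(propan-2-yl)silyl]oxy}-3,4-dihydro-2H-chromen-6-yl]piperidine-1-carbaldehyde F7. Hydrosilylation of F7 with 1,1,3,3-tetramethyldisiloxane and catalytic Mo(CO)6 in THF at 65 °C, a reduction that spares ketones, would convert the formyl group to methyl and give 15.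

## Further compounds

F1 | step 3 | (4-oxo-4H-pyran-2-yl)acetic acid | OC(=O)CC1=CC(=O)C=CO1
F2 | step 3 | (4-oxo-4H-pyran-2-yl)acetyl chloride | ClC(=O)CC1=CC(=O)C=CO1
F3 | step 4 | tert-butyl (2S)-2-(2-{4-[(tert-butyldimethylsilyl)oxy]phenyl}-5-hydroxy-4-oxo-7-{[tri(propan-2-yl)silyl]oxy}-4H-chromen-6-yl)piperidine-1-carboxylate | CC(C)(C)OC(=O)N1CCCC[C@H]1c1c(O[Si](C(C)C)(C(C)C)C(C)C)cc2OC(=CC(=O)c2c1O)c1ccc(O[Si](C)(C)C(C)(C)C)cc1
F4 | step 4 | tert-butyl (2S)-2-[(2S,4S)-2-{4-[(tert-butyldimethylsilyl)oxy]phenyl}-4,5-dihydroxy-7-{[tri(propan-2-yl)silyl]oxy}-3,4-dihydro-2H-chromen-6-yl]piperidine-1-carboxylate | CC(C)(C)OC(=O)N1CCCC[C@H]1c1c(O[Si](C(C)C)(C(C)C)C(C)C)cc2c(c1O)[C@@H](O)C[C@@H](c1ccc(O[Si](C)(C)C(C)(C)C)cc1)O2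
F5 | step 1 | tert-butyl (2S)-2-formylpiperidine-1-carboxylate | CC(C)(C)OC(=O)N1CCCC[C@H]1C=O
F6 | step 1 | tert-butyl (2S)-2-ethynylpiperidine-1-carboxylate | CC(C)(C)OC(=O)N1CCCC[C@H]1C#C
F7 | step 6 | (2S)-2-[(2S)-2-{4-[(tert-butyldimethylsilyl)oxy]phenyl}-5-hydroxy-4-oxo-7-{[tri(propan-2-yl)silyl]oxy}-3,4-dihydro-2H-chromen-6-yl]piperidine-1-carbaldehyde | O=CN1CCCC[C@H]1c1c(O[Si](C(C)C)(C(C)C)C(C)C)cc2c(c1O)C(=O)C[C@@H](c1ccc(O[Si](C)(C)C(C)(C)C)cc1)O2
A1 | alternative 1 | (2S)-5,7-dihydroxy-2-(4-hydroxyphenyl)-2,3-dihydro-4H-chromen-4-one (naringenin) | O=C1C[C@@H](c2ccc(O)cc2)Oc2cc(O)cc(O)c12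
A2 | alternative 1 | 1-methyl-2,3,4,5-tetrahydropyridin-1-ium | C[N+]1=CCCCC1
A3 | alternative 1 | (2S)-5,7-dihydroxy-2-(4-hydroxyphenyl)-8-(1-methylpiperidin-2-yl)-2,3-dihydro-4H-chromen-4-one (both C2' epimers) | CN1CCCCC1c1c(O)cc(O)c2c1O[C@H](c1ccc(O)cc1)CC2=O
A4 | alternative 2 | methyl 2-{3-[(2S)-1-(tert-butoxycarbonyl)piperidin-2-yl]-2-oxopropyl}-4-oxo-4H-pyran-3-carboxylate | CC(C)(C)OC(=O)N1CCCC[C@H]1CC(=O)CC1=C(C(=O)OC)C(=O)C=CO1
A5 | alternative 2 | tert-butyl (2S)-2-(5,7-dihydroxy-4-oxo-4H-chromen-6-yl)piperidine-1-carboxylate | CC(C)(C)OC(=O)N1CCCC[C@H]1c1c(O)cc2OC=CC(=O)c2c1O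
A6 | alternative 3 | (2S)-6-bromo-5,7-bis(methoxymethoxy)-2-[4-(methoxymethoxy)phenyl]-2,3-dihydro-4H-chromen-4-one | Brc1c(OCOC)cc2c(c1OCOC)C(=O)C[C@@H](c1ccc(OCOC)cc1)O2
A7 | alternative 3 | chloro[(2R)-1-(tert-butoxycarbonyl)piperidin-2-yl]zinc | CC(C)(C)OC(=O)N1CCCC[C@H]1[Zn]Cl
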